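The cyclopentane (C1 = carbinol carbon with CH3/OH, C2 = CH carrying the polyene, C3 = CH carrying the 2-hydroxypropan-2-yl group, C4 and C5 = the two CH2) is treated as a contracted cyclohexene. The C1–OH and the first chain carbon form an aldol retron; opening it and re-joining the two carbonyl carbons as an alkene gives (R)-α-terpineol, which derives from the "para" Diels–Alder adduct of isoprene and an acrylate. The key step is this catalytic enantioselective cycloaddition: it forms the C4–C5 and C2–C3 ring bonds and the C3 stereocentre at once in a temporary six-membered ring. Ozonolysis/aldol contraction, epoxidation and reductive opening then set C1 and C2; Wittig reactions add the polyene.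

Key step: step 1

Remark: crocetin dialdehyde (the C20 dialdehyde), (E)-geranyl bromide and both enantiomers of the o-tolyl oxazaborolidine are taken as purchasable. Ring atoms are numbered as in the paragraph above and carotenoid numbering is used only for chain positions. New disubstituted double bonds from the Wittig steps are equilibrated to E in the usual way.

Step 1
Reactants: 1 isoprene; 2 2,2,2-trifluoroethyl acrylate
Product: 3 2,2,2-trifluoroethyl (1R)-4-methylcyclohex-3-ene-1-carboxylate
Conditions: (3aS)-1-(2-methylphenyl)-3,3-diphenyltetrahydro-1H,3H-pyrrolo[1,2-c][1,3,2]oxazaborole (C24H24BNO, 10 mol %) + Tf2NH (10 mol %), 1 (5 equiv), CH2Cl2, −20 °C to rt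
Reagents that add atoms: none
Why: The N-protonated oxazaborolidine binds the ester carbonyl at boron and lowers the acrylate LUMO, and a concerted, asynchronous normal-demand [4+2] cycloaddition joins the acrylate CH2 (future C4) to the isoprene CH2 next to the methyl-bearing carbon (future C5) and the acrylate α-carbon (future C3) to the other diene terminus (future C2). The closest known reaction type is the cationic oxazaborolidine-catalysed Diels–Alder reaction of trifluoroethyl acrylate with simple acyclic dienes. The six-membered ring is closed by suprafacial [4π+2π] cycloaddition with both σ-bonds formed in the same step; this ring is temporary, and its double bond later supplies the ketone and aldehyde for ring contraction. The only new stereocentre, the ester-bearing carbon, is set by the catalyst, whose aryl groups shield one face of the boron-bound acrylate; the (S)-catalyst is chosen as the antipode that, as far as recalled, gives (R)-cyclohex-3-enecarboxylates, and the sense should be checked by the rotation of 5 against (R)-(+)-α-terpineol. The step needs "para" (1,4) regioselectivity, secured by the larger HOMO coefficient at the isoprene terminus adjacent to the methyl-substituted carbon and amplified by the Lewis acid, and enantioface selectivity, secured by the two-point binding of the ester to the catalyst.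

Step 2
Reactants: 3 2,2,2-trifluoroethyl (1R)-4-methylcyclohex-3-ene-1-carboxylate
Product: 5 (R)-α-terpineol, via methyl ketone 4 (not isolated)
Conditions: MeMgBr (3.5 equiv), THF, −20 to 0 °C; aq. NH4Cl
Reagents that add atoms: methylmagnesium bromide, C[Mg]Br
Why: Double Grignard addition to the activated ester runs through ketone 4 to the tertiary alcohol, and fast addition at low temperature outpaces enolisation, so the existing stereocentre is kept and no new one is formed.

Step 3
Reactants: 5 (R)-α-terpineol
Product: 7 (5R)-5-(2-hydroxypropan-2-yl)-2-methylcyclopent-1-ene-1-carbaldehyde, via keto-lactol 6 (not isolated)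
Conditions: O3, CH2Cl2, −78 °C; Me2S, −78 °C to rt; concentrate; then piperidine (0.3 equiv), AcOH (0.3 equiv), toluene, 80 °C
Reagents that add atoms: ozone, [O-][O+]=O
Why: Ozonolysis with reductive work-up cleaves the only C=C to the keto aldehyde (held as lactol 6 by the tertiary OH), and the piperidinium acetate aldol condensation runs through the enamine of the aldehyde, which attacks the methyl ketone (5-exo-trig, forming C1–C2) and dehydrates to the conjugated tetrasubstituted enal; the stereocentre is not enolisable and no new one is formed.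

Step 4
Reactants: 7 (5R)-5-(2-hydroxypropan-2-yl)-2-methylcyclopent-1-ene-1-carbaldehyde
Product: 9 (3aS,6R,6aS)-6,6a-epoxy-3,3,6-trimethylhexahydro-1H-cyclopenta[c]furan-1-ol (anomer mixture), via epoxy aldehyde 8 (not isolated)
Conditions: 30 % H2O2, NaOH (aq), MeOH, 0 °C
Reagents that add atoms: hydrogen peroxide, OO
Why: In this Weitz–Scheffer nucleophilic epoxidation hydroperoxide adds reversibly to the β-carbon and the enolate closes the oxirane on the ring face anti to the bulky 2-hydroxypropan-2-yl group at the adjacent stereocentre, which sets both oxirane carbons (oxygen at C1 on the required face); the formyl group is thereby placed syn to the tertiary OH and is trapped as the cis-fused lactol 9, which only this diastereomer can form.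

Step 5
Reactants: 9 (3aS,6R,6aS)-6,6a-epoxy-3,3,6-trimethylhexahydro-1H-cyclopenta[c]furan-1-ol
Product: 10 (3aS,6R,6aS)-6,6a-epoxy-3,3,6-trimethylhexahydro-1H-cyclopenta[c]furan-1-one
Conditions: TEMPO (10 mol %), PhI(OAc)2 (1.3 equiv), CH2Cl2, rt
Reagents that add atoms: none
Why: Oxoammonium (TEMPO/PhI(OAc)2) oxidation converts the lactol into the γ-lactone under nearly neutral conditions that leave the tetrasubstituted epoxide intact, and no stereocentre is touched.

Step 6
Reactants: 10 (3aS,6R,6aS)-6,6a-epoxy-3,3,6-trimethylhexahydro-1H-cyclopenta[c]furan-1-one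
Product: 11 (3aR,6R,6aR)-6-hydroxy-3,3,6-trimethylhexahydro-1H-cyclopenta[c]furan-1-one
Conditions: SmI2 (2.5 equiv), THF/HMPA, Me2NCH2CH2OH, 0 °C
Reagents that add atoms: none
Why: Reductive cleavage of the α,β-epoxy lactone by SmI2 (two single-electron transfers) breaks only the Cα–O bond, so the tertiary carbinol centre C1 keeps the oxygen configuration from step 4, and protonation of the samarium enolate at the ring-fusion carbon C2 can only give the cis-fused bicyclo[3.3.0] lactone, which places the carbonyl carbon cis to the CMe2–O carbon and trans to the new OH.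

Step 7
Reactants: 11 (3aR,6R,6aR)-6-hydroxy-3,3,6-trimethylhexahydro-1H-cyclopenta[c]furan-1-one
Product: 12 (3aR,6R,6aR)-3,3,6-trimethylhexahydro-1H-cyclopenta[c]furan-1,6-diol (anomer mixture)
Conditions: i-Bu2AlH (2.2 equiv), CH2Cl2, −78 °C; aq. KNaC4H4O6 (Rochelle salt)
Reagents that add atoms: none
Why: Half-reduction of the γ-lactone by i-Bu2AlH at −78 °C stops at the aluminium hemiacetal and gives the lactol as the masked trans β-hydroxy aldehyde, with no ring stereocentre altered.

Step 8
Reactants: 13 (E)-geranyl bromide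
Product: 14 [(2E)-3,7-dimethylocta-2,6-dien-1-yl]triphenylphosphonium bromide
Conditions: PPh3, toluene, rt, dark
Reagents that add atoms: triphenylphosphine, c1ccc(cc1)P(c1ccccc1)c1ccccc1
Why: SN2 quaternisation of triphenylphosphine by the primary allylic bromide (phosphonium salt formation) retains the 2E double bond.

Step 9
Reactants: 14 [(2E)-3,7-dimethylocta-2,6-dien-1-yl]triphenylphosphonium bromide; 15 crocetin dialdehyde
Product: 17 (all-E)-8'-apo-ψ-caroten-8'-al (apo-8'-lycopenal), via geranylidene ylide 16 (not isolated)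
Conditions: NaOMe, MeOH/CH2Cl2, 0 °C to rt, 15 in excess (2.5 equiv, recovered); then I2 (cat.), hexane/CH2Cl2, daylight
Reagents that add atoms: none
Why: Wittig olefination of one formyl group of the symmetric dialdehyde (kept in excess) with the semi-stabilised allylic ylide 16 builds the 7',8' double bond, and iodine-catalysed equilibration converts the E/Z mixture at this bond into the all-E aldehyde.

Step 10
Reactants: 17 (all-E)-8'-apo-ψ-caroten-8'-al
Product: 18 (all-E)-8'-apo-ψ-caroten-8'-ol
Conditions: NaBH4, EtOH/THF, 0 °C, dark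
Reagents that add atoms: none
Why: Borohydride 1,2-reduction of the polyenal gives the primary allylic alcohol without touching the polyene.

Step 11
Reactants: 18 (all-E)-8'-apo-ψ-caroten-8'-ol
Product: 19 [(all-E)-8'-apo-ψ-caroten-8'-yl]triphenylphosphonium bromide
Conditions: PPh3·HBr (1.1 equiv), MeOH/CH2Cl2, rt, dark
Reagents that add atoms: triphenylphosphine hydrobromide, [Br-].[PH+](c1ccccc1)(c1ccccc1)c1ccccc1
Why: Ionisation of the allylic alcohol by HBr and capture of the delocalised polyenyl cation at its primary terminus by triphenylphosphine (retinyl-type phosphonium salt formation) gives the fully conjugated salt.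

Step 12
Reactants: 12 (3aR,6R,6aR)-3,3,6-trimethylhexahydro-1H-cyclopenta[c]furan-1,6-diol; 19 [(all-E)-8'-apo-ψ-caroten-8'-yl]triphenylphosphonium bromide
Product: 22 (all-E,2R,5R,6R)-2,6-cyclolycopene-1,5-diol (target), via polyenylidene ylide 20 (not isolated), via hydroxy aldehyde 21 (not isolated)
Conditions: 1,2-epoxybutane/EtOH, reflux, N2, dark; then reflux in EtOH (Z to E), crystallise
Reagents that add atoms: none
Why: In this Wittig olefination under neutral conditions bromide opens 1,2-epoxybutane and the resulting alkoxide generates ylide 20, which intercepts the open-chain tautomer 21 of the lactol, so that the base-free medium should avoid retro-aldol cleavage and epimerisation at the aldehyde α-carbon; the new 7,8 double bond is equilibrated to E and the three ring stereocentres are carried over unchanged.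

Compound list
1 | isoprene (2-methylbuta-1,3-diene) | C=CC(C)=C | starting material
2 | 2,2,2-trifluoroethyl acrylate | C=CC(=O)OCC(F)(F)F | starting material
3 | 2,2,2-trifluoroethyl (1R)-4-methylcyclohex-3-ene-1-carboxylate | CC1=CC[C@@H](CC1)C(=O)OCC(F)(F)F | intermediate
4 | 1-[(1R)-4-methylcyclohex-3-en-1-yl]ethan-1-one (methyl ketone) | CC1=CC[C@@H](CC1)C(C)=O | intermediate
5 | (R)-α-terpineol, 2-[(1R)-4-methylcyclohex-3-en-1-yl]propan-2-ol | CC1=CC[C@@H](CC1)C(C)(C)O | intermediate
6 | (4R)-5,5-dimethyl-4-(3-oxobutyl)oxolan-2-ol (keto-lactol, anomer mixture) | CC(=O)CC[C@@H]1CC(O)OC1(C)C | intermediate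
7 | (5R)-5-(2-hydroxypropan-2-yl)-2-methylcyclopent-1-ene-1-carbaldehyde | CC1=C(C=O)[C@@H](CC1)C(C)(C)O | intermediate
8 | (1S,2S,5R)-2-(2-hydroxypropan-2-yl)-5-methyl-6-oxabicyclo[3.1.0]hexane-1-carbaldehyde (epoxide oxygen trans to the hydroxypropyl group) | O=C[C@@]12O[C@]1(C)CC[C@H]2C(C)(C)O | intermediate
9 | (3aS,6R,6aS)-6,6a-epoxy-3,3,6-trimethylhexahydro-1H-cyclopenta[c]furan-1-ol (anomer mixture) | CC1(C)OC(O)[C@@]23O[C@]2(C)CC[C@@H]13 | intermediate
10 | (3aS,6R,6aS)-6,6a-epoxy-3,3,6-trimethylhexahydro-1H-cyclopenta[c]furan-1-one | CC1(C)OC(=O)[C@@]23O[C@]2(C)CC[C@@H]13 | intermediate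
11 | (3aR,6R,6aR)-6-hydroxy-3,3,6-trimethylhexahydro-1H-cyclopenta[c]furan-1-one (cis-fused, OH trans to the carbonyl carbon) | CC1(C)OC(=O)[C@@H]2[C@H]1CC[C@@]2(C)O | intermediate
12 | (3aR,6R,6aR)-3,3,6-trimethylhexahydro-1H-cyclopenta[c]furan-1,6-diol (anomer mixture) | CC1(C)OC(O)[C@@H]2[C@H]1CC[C@@]2(C)O | intermediate
13 | (E)-geranyl bromide, (2E)-1-bromo-3,7-dimethylocta-2,6-diene | CC(C)=CCC/C(C)=C/CBr | starting material
14 | [(2E)-3,7-dimethylocta-2,6-dien-1-yl]triphenylphosphonium bromide | CC(C)=CCC/C(C)=C/C[P+](c1ccccc1)(c1ccccc1)c1ccccc1.[Br-] | intermediate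
15 | crocetin dialdehyde, (all-E)-2,6,11,15-tetramethylhexadeca-2,4,6,8,10,12,14-heptaenedial | O=C/C(C)=C/C=C/C(C)=C/C=C/C=C(C)/C=C/C=C(C)/C=O | starting material
16 | [(2E)-3,7-dimethylocta-2,6-dien-1-ylidene]triphenylphosphorane (geranylidene ylide) | CC(C)=CCC/C(C)=C/C=P(c1ccccc1)(c1ccccc1)c1ccccc1 | intermediate
17 | (all-E)-8'-apo-ψ-caroten-8'-al, (all-E)-2,6,11,15,19,23-hexamethyltetracosa-2,4,6,8,10,12,14,16,18,22-decaenal | CC(C)=CCC/C(C)=C/C=C/C(C)=C/C=C/C(C)=C/C=C/C=C(C)/C=C/C=C(C)/C=O | intermediate
18 | (all-E)-8'-apo-ψ-caroten-8'-ol | CC(C)=CCC/C(C)=C/C=C/C(C)=C/C=C/C(C)=C/C=C/C=C(C)/C=C/C=C(C)/CO | intermediate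
19 | [(all-E)-8'-apo-ψ-caroten-8'-yl]triphenylphosphonium bromide | CC(C)=CCC/C(C)=C/C=C/C(C)=C/C=C/C(C)=C/C=C/C=C(C)/C=C/C=C(C)/C[P+](c1ccccc1)(c1ccccc1)c1ccccc1.[Br-] | intermediate
20 | [(all-E)-8'-apo-ψ-caroten-8'-ylidene]triphenylphosphorane (polyenylidene ylide) | CC(C)=CCC/C(C)=C/C=C/C(C)=C/C=C/C(C)=C/C=C/C=C(C)/C=C/C=C(C)/C=P(c1ccccc1)(c1ccccc1)c1ccccc1 | intermediate
21 | (1R,2R,5R)-2-hydroxy-5-(2-hydroxypropan-2-yl)-2-methylcyclopentane-1-carbaldehyde (open form of 12) | O=C[C@@H]1[C@H](C(C)(C)O)CC[C@@]1(C)O | intermediate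
22 | (all-E,2R,5R,6R)-2,6-cyclolycopene-1,5-diol; ring: (1R,2R,3R)-3-(2-hydroxypropan-2-yl)-1-methyl-2-(polyenyl)cyclopentan-1-ol | CC(C)=CCC/C(C)=C/C=C/C(C)=C/C=C/C(C)=C/C=C/C=C(C)/C=C/C=C(C)/C=C/[C@@H]1[C@H](C(C)(C)O)CC[C@@]1(C)O | target

Total step count: 12. Longest linear sequence: 8 (steps 1 to 7, then step 12).

Steps most likely to fail

Step 12. The hindered bicyclic lactol may open only slowly, so that epimerisation at the aldehyde α-carbon or retro-aldol cleavage of the open form competes with olefination. The fallback sets out from 11 and comes back at 22. The lactone of 11 is opened with MeNH(OMe)·HCl and i-PrMgCl to the Weinreb amide diol F6. Both tertiary hydroxyls are capped with Et3SiOTf and 2,6-lutidine to give the bis(triethylsilyl) ether F7. i-Bu2AlH at −78 °C then releases the open-chain protected aldehyde F8, which can form neither a lactol nor a free β-alkoxide. F8 is olefinated at −78 °C with ylide 20, preformed from 19 and NaN(SiMe3)2, to the bis(triethylsilyl) ether of the target F9, and Bu4NF removes both silyl groups to give 22.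

Step 4. The nucleophilic epoxidation of the tetrasubstituted enal may show insufficient facial discrimination, or the formyl group may suffer Dakin-type oxidation. The fallback sets out from 7 and comes back at 10. Pinnick oxidation (NaClO2, NaH2PO4, 2-methylbut-2-ene) gives the hydroxy acid F4, and carbodiimide lactonisation (EDC·HCl, DMAP) gives the bicyclic α-alkylidene lactone F5. An electrophilic dioxirane generated in the flask (CF3COCH3, Oxone 2KHSO5·KHSO4·K2SO4, NaHCO3, MeCN/H2O, 0 °C) then epoxidises the convex face of F5, anti to the CMe2–O carbon, to give 10.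

Step 1. Enantioface discrimination (or its sense) and para/meta regiocontrol may erode with the small, weakly biased diene. The fallback sets out from 1 and comes back at 5. The auxiliary-bound dienophile (4S)-3-acryloyl-4-benzyloxazolidin-2-one F1, made from (S)-4-benzyloxazolidin-2-one and acryloyl chloride, reacts with 1 under Et2AlCl in CH2Cl2 at −100 °C. The reaction goes through the chelated s-cis imide, whose benzyl group blocks one face, to give the (R)-configured cycloadduct imide F2. LiOCH2Ph transesterifies it to benzyl (1R)-4-methylcyclohex-3-ene-1-carboxylate F3 with recovery of the auxiliary, and MeMgBr converts F3 into 5.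

Further compounds
F1 | step 1 | (4S)-3-acryloyl-4-benzyloxazolidin-2-one | C=CC(=O)N1[C@@H](Cc2ccccc2)COC1=O
F2 | step 1 | (4S)-4-benzyl-3-{[(1R)-4-methylcyclohex-3-en-1-yl]carbonyl}oxazolidin-2-one | CC1=CC[C@@H](CC1)C(=O)N1[C@@H](Cc2ccccc2)COC1=O
F3 | step 1 | benzyl (1R)-4-methylcyclohex-3-ene-1-carboxylate | CC1=CC[C@@H](CC1)C(=O)OCc1ccccc1
F4 | step 4 | (5R)-5-(2-hydroxypropan-2-yl)-2-methylcyclopent-1-ene-1-carboxylic acid | CC1=C(C(O)=O)[C@@H](CC1)C(C)(C)O
F5 | step 4 | (3aR)-3,3,6-trimethyl-3,3a,4,5-tetrahydro-1H-cyclopenta[c]furan-1-one | CC1=C2C(=O)OC(C)(C)[C@@H]2CC1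
F6 | step 12 | (1R,2R,5R)-2-hydroxy-5-(2-hydroxypropan-2-yl)-N-methoxy-N,2-dimethylcyclopentane-1-carboxamide | CON(C)C(=O)[C@@H]1[C@H](C(C)(C)O)CC[C@@]1(C)O
F7 | step 12 | (1R,2R,5R)-N-methoxy-N,2-dimethyl-2-(triethylsilyloxy)-5-[2-(triethylsilyloxy)propan-2-yl]cyclopentane-1-carboxamide | CON(C)C(=O)[C@@H]1[C@H](C(C)(C)O[Si](CC)(CC)CC)CC[C@@]1(C)O[Si](CC)(CC)CC
F8 | step 12 | (1R,2R,5R)-2-methyl-2-(triethylsilyloxy)-5-[2-(triethylsilyloxy)propan-2-yl]cyclopentane-1-carbaldehyde | O=C[C@@H]1[C@H](C(C)(C)O[Si](CC)(CC)CC)CC[C@@]1(C)O[Si](CC)(CC)CC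
F9 | step 12 | bis(triethylsilyl) ether of (all-E,2R,5R,6R)-2,6-cyclolycopene-1,5-diol | CC(C)=CCC/C(C)=C/C=C/C(C)=C/C=C/C(C)=C/C=C/C=C(C)/C=C/C=C(C)/C=C/[C@@H]1[C@H](C(C)(C)O[Si](CC)(CC)CC)CC[C@@]1(C)O[Si](CC)(CC)CC
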